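**Strategy.** Each cyclopentanol ring is read as a three-carbon unit, C5(pyranyl)–C1(OH)–C2(isopropenyl), closed by an unsubstituted C3–C4 ethano bridge. Both ring bonds to that bridge (C4–C5 and C2–C3) are made in one anionic [3+2] annulation. The dianion of a β-hydroxy-γ,δ-epoxy ester adds to phenyl vinyl sulfone, an ethylene equivalent, and the resulting sulfonyl carbanion opens the epoxide 5-exo. The carbinol centre steers C5 (anti addition) and the epoxide sets C2 by inversion; the sulfone is then removed. The twofold-symmetric skeleton is completed two-directionally from a central bis(vinylsilane): double ketone synthesis, double reduction, double vinylsilane–oxocarbenium cyclization.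

Key step: step 4

Remark: ring locants above are C1 carbinol, C2 isopropenyl-bearing, C3/C4 methylene, C5 pyranyl-bearing; the sulfonyl-bearing centre of 9 is removed in step 5 and is left unspecified.

**Step 1**
Reactants: 1 3-methylbut-2-en-1-ol
Product: 2 [(2R)-3,3-dimethyloxiran-2-yl]methanol
Conditions: Ti(OiPr)4 (cat.), D-(−)-diethyl tartrate (cat.), t-BuOOH, 4 Å MS, CH2Cl2, −20 °C
Reagents that add atoms: tert-butyl hydroperoxide, CC(C)(C)OO
Why: Sharpless asymmetric epoxidation, in which the titanium–D-(−)-tartrate complex should deliver oxygen to the face that gives the 2R epoxide (L-(+)-tartrate gives 2S), setting the centre that becomes the isopropenyl-bearing ring carbon.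

**Step 2**
Reactants: 2 [(2R)-3,3-dimethyloxiran-2-yl]methanol
Product: 3 (2S)-3,3-dimethyloxirane-2-carbaldehyde
Conditions: Dess–Martin periodinane, NaHCO3, CH2Cl2, 0 °C to rt; concentrated cold and used at once
Reagents that add atoms: none
Why: Buffered Dess–Martin oxidation should give the volatile epoxy aldehyde without opening the epoxide or epimerising the α-centre.

**Step 3**
Reactants: 3 (2S)-3,3-dimethyloxirane-2-carbaldehyde; 4 methyl acetate
Product: 5 methyl (3R)-3-[(2R)-3,3-dimethyloxiran-2-yl]-3-hydroxypropanoate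
Conditions: LiN(i-Pr)2, 4, THF, −78 °C; then 3, −78 °C; chromatographic removal of the minor syn isomer
Reagents that add atoms: none
Why: Aldol addition of the lithium ester enolate, in which Felkin–Anh/Cornforth attack anti to the epoxide C–O bond of this cis-substituted epoxy aldehyde should give the anti (erythro) epoxy alcohol and so set the carbinol centre (3R).

**Step 4**
Reactants: 5 methyl (3R)-3-[(2R)-3,3-dimethyloxiran-2-yl]-3-hydroxypropanoate; 6 phenyl vinyl sulfone
Product: 9 methyl (1S,2R,3S)-2-hydroxy-3-(2-hydroxypropan-2-yl)-4-(phenylsulfonyl)cyclopentane-1-carboxylate, via dilithium alkoxide–enolate 7 (not isolated), via lithiated sulfone adduct 8 (not isolated)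
Conditions: LiN(i-Pr)2 (2.1 equiv), THF, −78 to −50 °C; then 6 (1.0 equiv), −78 °C; then DMPU, −78 to 0 °C; aqueous work-up
Reagents that add atoms: none
Why: Two equivalents of base give the lithium alkoxide–ester enolate 7, whose α-carbon adds to the β-carbon of 6 to give the α-sulfonyl carbanion 8, and this carbanion opens the epoxide at its secondary carbon to close the ring. The sequence is a Michael-initiated ring closure (conjugate addition followed by intramolecular alkylation), which joins a Fráter–Seebach dianion addition to a sulfone-carbanion epoxide opening. The cyclopentane closes in the 5-exo-tet mode, the breaking epoxide C–O bond lying outside the new ring. The ester-bearing centre is set by attack on the chelated dianion anti to the epoxide-bearing substituent, which places CO2Me trans to OH, and the carbon bearing the 2-hydroxypropan-2-yl group is set by inversion at the epoxide carbon, which places that group cis to OH. The step needs C-addition of the enolate before any attack on the epoxide and 5-exo over 6-endo or 3-exo opening; the low addition temperature, a single equivalent of 6, the fully substituted other epoxide carbon and the strain of a cyclopropane should secure this.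

**Step 5**
Reactants: 9 methyl (1S,2R,3S)-2-hydroxy-3-(2-hydroxypropan-2-yl)-4-(phenylsulfonyl)cyclopentane-1-carboxylate
Product: 10 methyl (1S,2S,3S)-2-hydroxy-3-(2-hydroxypropan-2-yl)cyclopentane-1-carboxylate
Conditions: 6% Na(Hg), Na2HPO4, MeOH–THF, −20 °C
Reagents that add atoms: none
Why: Reductive desulfonylation by electron transfer should cleave the C–S bond to leave the ring CH2, while the buffer protects the ester and its α-centre.

**Step 6**
Reactants: 10 methyl (1S,2S,3S)-2-hydroxy-3-(2-hydroxypropan-2-yl)cyclopentane-1-carboxylate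
Product: 11 methyl (1S,2S,3S)-2-[(tert-butyldimethylsilyl)oxy]-3-(2-hydroxypropan-2-yl)cyclopentane-1-carboxylate
Conditions: TBSOTf (1.05 equiv), 2,6-lutidine, CH2Cl2, −78 °C
Reagents that add atoms: tert-butyldimethylsilyl triflate, CC(C)(C)[Si](C)(C)OS(=O)(=O)C(F)(F)F
Why: The secondary carbinol should silylate far faster than the tertiary one at low temperature, and the silyl ether later keeps this oxygen from forming an oxocarbenium ion next to the isopropenyl group.

**Step 7**
Reactants: 11 methyl (1S,2S,3S)-2-[(tert-butyldimethylsilyl)oxy]-3-(2-hydroxypropan-2-yl)cyclopentane-1-carboxylate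
Product: 12 methyl (1S,2S,3R)-2-[(tert-butyldimethylsilyl)oxy]-3-(prop-1-en-2-yl)cyclopentane-1-carboxylate
Conditions: SOCl2, pyridine, −20 to 0 °C; any minor isopropylidene isomer removed on AgNO3-impregnated silica gel
Reagents that add atoms: none
Why: E2 dehydration of the tertiary chlorosulfite should take a methyl hydrogen in preference to the hindered ring methine hydrogen next to the silyloxy group, giving the isopropenyl group and leaving the ring centre untouched.

**Step 8**
Reactants: 12 methyl (1S,2S,3R)-2-[(tert-butyldimethylsilyl)oxy]-3-(prop-1-en-2-yl)cyclopentane-1-carboxylate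
Product: 13 (1S,2S,3R)-2-[(tert-butyldimethylsilyl)oxy]-N-methoxy-N-methyl-3-(prop-1-en-2-yl)cyclopentane-1-carboxamide
Conditions: MeNH(OMe)·HCl, i-PrMgCl, THF, −20 to 0 °C
Reagents that add atoms: N,O-dimethylhydroxylamine hydrochloride, CNOC.Cl
Why: Direct aminolysis of the ester by the chloromagnesium amide gives the Weinreb amide, and since the trans arrangement of acyl and silyloxy groups is the thermodynamic one no epimerisation is expected.

**Step 9**
Reactants: 14 hexa-1,5-diyne
Product: 15 1,6-bis(trimethylsilyl)hexa-1,5-diyne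
Conditions: n-BuLi (2.2 equiv), THF, −78 °C; then Me3SiCl (2.4 equiv)
Reagents that add atoms: chlorotrimethylsilane, C[Si](C)(C)Cl
Why: Double deprotonation of the terminal alkynes followed by C-silylation at both ends.

**Step 10**
Reactants: 15 1,6-bis(trimethylsilyl)hexa-1,5-diyne; 16 ethylene oxide (2 equiv, one per alkenyl–aluminium bond)
Product: 19 (3Z,7Z)-3,8-bis(trimethylsilyl)deca-3,7-diene-1,10-diol, via bis(alkenylalane) 17 (not isolated), via dilithium bis(alanate) 18 (not isolated)
Conditions: i-Bu2AlH (2.4 equiv), N-methylpyrrolidine (2.4 equiv), heptane, 60 °C; then MeLi (2.4 equiv), Et2O, 0 °C; then 16 (excess), 0 °C to rt; aqueous work-up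
Reagents that add atoms: ethylene oxide (second equivalent of 16), C1CO1
Why: cis-Hydroalumination of each silylalkyne in the presence of the amine donor places Al geminal to Si, and each of the two alanate centres transfers its alkenyl group to one molecule of ethylene oxide with retention, so each new CH2CH2OH chain is trans to the central chain and Si is cis to it (Z).

**Step 11**
Reactants: 19 (3Z,7Z)-3,8-bis(trimethylsilyl)deca-3,7-diene-1,10-diol
Product: 20 (3Z,7Z)-1,10-diiodo-3,8-bis(trimethylsilyl)deca-3,7-diene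
Conditions: I2, PPh3, imidazole, CH2Cl2, 0 °C to rt
Reagents that add atoms: iodine, II
Why: Appel-type iodination of the two primary alcohols, in which the preformed phosphine–iodine complex should spare the vinylsilanes.

**Step 12**
Reactants: 20 (3Z,7Z)-1,10-diiodo-3,8-bis(trimethylsilyl)deca-3,7-diene; 13 (1S,2S,3R)-2-[(tert-butyldimethylsilyl)oxy]-N-methoxy-N-methyl-3-(prop-1-en-2-yl)cyclopentane-1-carboxamide (2 equiv, one per carbon–lithium bond)
Product: 22 (4Z,8Z)-1,12-bis[(1S,2S,3R)-2-[(tert-butyldimethylsilyl)oxy]-3-(prop-1-en-2-yl)cyclopentyl]-4,9-bis(trimethylsilyl)dodeca-4,8-diene-1,12-dione, via dilithium reagent 21 (not isolated)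
Conditions: t-BuLi (4.2 equiv), Et2O–pentane, −78 °C; then 13 (2.2 equiv), THF, −78 to 0 °C; aqueous work-up
Reagents that add atoms: Weinreb amide 13 (second equivalent), C=C(C)[C@H]1CC[C@H](C(=O)N(C)OC)[C@H]1O[Si](C)(C)C(C)(C)C
Why: Iodine–lithium exchange gives the bis(alkyllithium) 21, each carbon–lithium bond of which should add once to one molecule of 13 because the chelated tetrahedral intermediate persists until work-up (Weinreb ketone synthesis run in both directions, two molecules of 13 per molecule of 20).

**Step 13**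
Reactants: 22 (4Z,8Z)-1,12-bis[(1S,2S,3R)-2-[(tert-butyldimethylsilyl)oxy]-3-(prop-1-en-2-yl)cyclopentyl]-4,9-bis(trimethylsilyl)dodeca-4,8-diene-1,12-dione
Product: 23 (1R,4Z,8Z,12R)-1,12-bis[(1R,2S,3R)-2-[(tert-butyldimethylsilyl)oxy]-3-(prop-1-en-2-yl)cyclopentyl]-4,9-bis(trimethylsilyl)dodeca-4,8-diene-1,12-diol
Conditions: LiBH(s-Bu)3 (2.5 equiv), THF, −78 °C
Reagents that add atoms: none
Why: Felkin–Anh reduction, in which the bulky hydride should attack each ketone anti to the silyloxy-bearing ring carbon and give the R carbinol that is 1,3-syn to the silyloxy group, the same at both ends.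

**Step 14**
Reactants: 23 (1R,4Z,8Z,12R)-1,12-bis[(1R,2S,3R)-2-[(tert-butyldimethylsilyl)oxy]-3-(prop-1-en-2-yl)cyclopentyl]-4,9-bis(trimethylsilyl)dodeca-4,8-diene-1,12-diol
Product: 24 the bis[(2-methoxyethoxy)methyl] ether of 23
Conditions: MEMCl (4 equiv), i-Pr2NEt, CH2Cl2, 0 to 40 °C
Reagents that add atoms: 2-methoxyethoxymethyl chloride, COCCOCCl
Why: O-Alkylation of both secondary alcohols gives the acetal that serves as the oxocarbenium precursor and supplies the OCH2 carbon of each tetrahydropyran ring.

**Step 15**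
Reactants: 24 the bis[(2-methoxyethoxy)methyl] ether of 23
Product: 25 testudinariol A bis(tert-butyldimethylsilyl) ether
Conditions: SnCl4 (2.5 equiv), CH2Cl2, −20 °C
Reagents that add atoms: none
Why: Acetal-initiated, vinylsilane-terminated (Prins-type) cyclization, in which SnCl4 ionises each MEM ether to an oxocarbenium ion, the silicon-bearing alkene carbon attacks it 6-exo, and loss of silicon from the β-silyl cation with retention should give the exocyclic Z-alkene, while the silyl-protected ring oxygen cannot form a competing oxocarbenium ion.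

**Step 16**
Reactants: 25 testudinariol A bis(tert-butyldimethylsilyl) ether
Product: 26 testudinariol A
Conditions: Bu4NF, THF, rt to 40 °C
Reagents that add atoms: none
Why: Fluoride should cleave the two silyl ethers without touching the alkenes or the rings.

**Compound list**
1 | 3-methylbut-2-en-1-ol | CC(C)=CCO | starting material
2 | [(2R)-3,3-dimethyloxiran-2-yl]methanol | OC[C@H]1OC1(C)C | intermediate
3 | (2S)-3,3-dimethyloxirane-2-carbaldehyde | O=C[C@H]1OC1(C)C | intermediate
4 | methyl acetate | COC(C)=O | starting material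
5 | methyl (3R)-3-[(2R)-3,3-dimethyloxiran-2-yl]-3-hydroxypropanoate | COC(=O)C[C@@H](O)[C@H]1OC1(C)C | intermediate
6 | phenyl vinyl sulfone | C=CS(=O)(=O)c1ccccc1 | starting material
7 | dilithium alkoxide–enolate of 5 | [Li+].[Li+].COC([O-])=C[C@@H]([O-])[C@H]1OC1(C)C | intermediate
8 | dilithium salt of the Michael adduct (alkoxide and α-sulfonyl carbanion) | [Li+].[Li+].COC(=O)[C@@H](C[CH-]S(=O)(=O)c1ccccc1)[C@@H]([O-])[C@H]1OC1(C)C | intermediate
9 | methyl (1S,2R,3S)-2-hydroxy-3-(2-hydroxypropan-2-yl)-4-(phenylsulfonyl)cyclopentane-1-carboxylate (C4 unspecified) | CC(C)(O)[C@H]1C(S(=O)(=O)c2ccccc2)C[C@H](C(=O)OC)[C@H]1O | intermediate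
10 | methyl (1S,2S,3S)-2-hydroxy-3-(2-hydroxypropan-2-yl)cyclopentane-1-carboxylate | CC(C)(O)[C@H]1CC[C@H](C(=O)OC)[C@H]1O | intermediate
11 | methyl (1S,2S,3S)-2-[(tert-butyldimethylsilyl)oxy]-3-(2-hydroxypropan-2-yl)cyclopentane-1-carboxylate | CC(C)(O)[C@H]1CC[C@H](C(=O)OC)[C@H]1O[Si](C)(C)C(C)(C)C | intermediate
12 | methyl (1S,2S,3R)-2-[(tert-butyldimethylsilyl)oxy]-3-(prop-1-en-2-yl)cyclopentane-1-carboxylate | C=C(C)[C@H]1CC[C@H](C(=O)OC)[C@H]1O[Si](C)(C)C(C)(C)C | intermediate
13 | (1S,2S,3R)-2-[(tert-butyldimethylsilyl)oxy]-N-methoxy-N-methyl-3-(prop-1-en-2-yl)cyclopentane-1-carboxamide | C=C(C)[C@H]1CC[C@H](C(=O)N(C)OC)[C@H]1O[Si](C)(C)C(C)(C)C | intermediate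
14 | hexa-1,5-diyne | C#CCCC#C | starting material
15 | 1,6-bis(trimethylsilyl)hexa-1,5-diyne | C[Si](C)(C)C#CCCC#C[Si](C)(C)C | intermediate
16 | ethylene oxide | C1CO1 | starting material
17 | (1Z,5Z)-1,6-bis(diisobutylalumanyl)-1,6-bis(trimethylsilyl)hexa-1,5-diene | CC(C)C[Al](CC(C)C)/C(=C/CC/C=C(/[Al](CC(C)C)CC(C)C)[Si](C)(C)C)[Si](C)(C)C | intermediate
18 | dilithium bis(methyl alanate) of 17 | [Li+].[Li+].CC(C)C[Al-](C)(CC(C)C)/C(=C/CC/C=C(/[Al-](C)(CC(C)C)CC(C)C)[Si](C)(C)C)[Si](C)(C)C | intermediate
19 | (3Z,7Z)-3,8-bis(trimethylsilyl)deca-3,7-diene-1,10-diol | OCC/C(=C/CC/C=C(/CCO)[Si](C)(C)C)[Si](C)(C)C | intermediate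
20 | (3Z,7Z)-1,10-diiodo-3,8-bis(trimethylsilyl)deca-3,7-diene | ICC/C(=C/CC/C=C(/CCI)[Si](C)(C)C)[Si](C)(C)C | intermediate
21 | (3Z,7Z)-1,10-dilithio-3,8-bis(trimethylsilyl)deca-3,7-diene | [Li]CC/C(=C/CC/C=C(/CC[Li])[Si](C)(C)C)[Si](C)(C)C | intermediate
22 | (4Z,8Z)-1,12-bis[(1S,2S,3R)-2-[(tert-butyldimethylsilyl)oxy]-3-(prop-1-en-2-yl)cyclopentyl]-4,9-bis(trimethylsilyl)dodeca-4,8-diene-1,12-dione | C=C(C)[C@H]1CC[C@H](C(=O)CC/C(=C/CC/C=C(/CCC(=O)[C@H]2CC[C@H](C(=C)C)[C@@H]2O[Si](C)(C)C(C)(C)C)[Si](C)(C)C)[Si](C)(C)C)[C@H]1O[Si](C)(C)C(C)(C)C | intermediate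
23 | (1R,4Z,8Z,12R)-1,12-bis[(1R,2S,3R)-2-[(tert-butyldimethylsilyl)oxy]-3-(prop-1-en-2-yl)cyclopentyl]-4,9-bis(trimethylsilyl)dodeca-4,8-diene-1,12-diol | C=C(C)[C@H]1CC[C@H]([C@H](O)CC/C(=C/CC/C=C(/CC[C@@H](O)[C@H]2CC[C@H](C(=C)C)[C@@H]2O[Si](C)(C)C(C)(C)C)[Si](C)(C)C)[Si](C)(C)C)[C@H]1O[Si](C)(C)C(C)(C)C | intermediate
24 | bis[(2-methoxyethoxy)methyl] ether of 23 (both chain carbinols, configuration unchanged) | C=C(C)[C@H]1CC[C@H]([C@H](OCOCCOC)CC/C(=C/CC/C=C(/CC[C@@H](OCOCCOC)[C@H]2CC[C@H](C(=C)C)[C@@H]2O[Si](C)(C)C(C)(C)C)[Si](C)(C)C)[Si](C)(C)C)[C@H]1O[Si](C)(C)C(C)(C)C | intermediate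
25 | testudinariol A bis(tert-butyldimethylsilyl) ether (both cyclopentanol oxygens silylated) | C=C(C)[C@H]1CC[C@H]([C@H]2CC/C(=C/CC/C=C3/CC[C@H]([C@H]4CC[C@H](C(=C)C)[C@@H]4O[Si](C)(C)C(C)(C)C)OC3)CO2)[C@H]1O[Si](C)(C)C(C)(C)C | intermediate
26 | testudinariol A | C=C(C)[C@H]1CC[C@H]([C@H]2CC/C(=C/CC/C=C3/CC[C@H]([C@H]4CC[C@H](C(=C)C)[C@@H]4O)OC3)CO2)[C@H]1O | target

**Total step count:** 16.
**Longest linear sequence:** 13 steps (steps 1–8, then 12–16).

**Steps most likely to fail**

1. Step 4. The dianion may be consumed before ring closure (3-exo attack of the enolate on its own epoxide, proton transfer from the ester α-position to the sulfonyl carbanion, oligomerisation of the vinyl sulfone), or the sulfonyl carbanion may fail to open the hindered epoxide while two alkoxides are present. Fallback, from 5 back to 9, with the two bonds made in separate operations: the conjugate addition is stopped at −78 °C with acetic acid to give the open-chain sulfone methyl (2S,3R)-3-[(2R)-3,3-dimethyloxiran-2-yl]-3-hydroxy-2-[2-(phenylsulfonyl)ethyl]propanoate F1. The carbinol is silylated (Et3SiCl, imidazole, DMF) to give the triethylsilyl ether F2. LiN(i-Pr)2 (1.05 equiv, THF, −78 °C) should then remove a proton from the unhindered α-sulfonyl CH2 faster than from the crowded ester methine, and BF3·OEt2 activates the epoxide so that this monoanion closes the ring 5-exo to the silylated cyclopentane F3. HF·pyridine removes the silyl group and returns 9.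

2. Step 13. Facial selectivity may be poor if the two ring carbons flanking the ketone-bearing centre are not differentiated strongly enough, and because two ketones are reduced independently even moderate selectivity gives a mixture of diastereomeric diols. Fallback, from 22 back to 23, with catalyst control in place of substrate control: Corey–Bakshi–Shibata reduction with the oxazaborolidine (S)-1-methyl-3,3-diphenyltetrahydro-1H,3H-pyrrolo[1,2-c][1,3,2]oxazaborole and catecholborane in toluene at −78 °C. The cyclopentyl group takes the role of the large ketone substituent and the primary chain that of the small one, so hydride should be delivered to the same face at both ketones to give the (1R,12R)-diol 23. Catecholborane is chosen because it should not hydroborate the isopropenyl or vinylsilane groups at this temperature. This fallback makes no new compound (none F0).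

3. Step 15. Cationic side reactions may compete with the double cyclization: protodesilylation of the vinylsilanes, attack of the oxocarbenium ions by the isopropenyl groups, or loss of the silyl ethers. Fallback, from 24 back to 25, with the ring C–O bond made under neutral conditions: iododesilylation with N-iodosuccinimide (MeCN, 0 °C, retention) gives the bis(vinyl iodide) F4. Stille coupling with Bu3SnCH2OH and Pd(PPh3)4 gives the bis(allylic alcohol) F5 with unchanged alkene geometry. ZnBr2 in CH2Cl2 removes the MEM groups to give the tetraol bis(tert-butyldimethylsilyl) ether F6. A double Mitsunobu cyclodehydration (PPh3, DIAD) activates the primary allylic alcohols and closes both tetrahydropyran rings through the secondary oxygens to give 25.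

**Further compounds**
F1 | step 4 | methyl (2S,3R)-3-[(2R)-3,3-dimethyloxiran-2-yl]-3-hydroxy-2-[2-(phenylsulfonyl)ethyl]propanoate | COC(=O)[C@@H](CCS(=O)(=O)c1ccccc1)[C@@H](O)[C@H]1OC1(C)C
F2 | step 4 | triethylsilyl ether, methyl (2S,3R)-3-[(2R)-3,3-dimethyloxiran-2-yl]-2-[2-(phenylsulfonyl)ethyl]-3-[(triethylsilyl)oxy]propanoate | COC(=O)[C@@H](CCS(=O)(=O)c1ccccc1)[C@@H](O[Si](CC)(CC)CC)[C@H]1OC1(C)C
F3 | step 4 | silylated cyclopentane, methyl (1S,2R,3S)-3-(2-hydroxypropan-2-yl)-4-(phenylsulfonyl)-2-[(triethylsilyl)oxy]cyclopentane-1-carboxylate (C4 unspecified) | CC(C)(O)[C@H]1C(S(=O)(=O)c2ccccc2)C[C@H](C(=O)OC)[C@H]1O[Si](CC)(CC)CC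
F0 | step 13 | none | none
F4 | step 15 | bis(vinyl iodide) from 24 (each SiMe3 replaced by I with retention) | C=C(C)[C@H]1CC[C@H]([C@H](OCOCCOC)CC/C(=C/CC/C=C(/CC[C@@H](OCOCCOC)[C@H]2CC[C@H](C(=C)C)[C@@H]2O[Si](C)(C)C(C)(C)C)I)I)[C@H]1O[Si](C)(C)C(C)(C)C
F5 | step 15 | bis(allylic alcohol) from F4 (each I replaced by CH2OH) | C=C(C)[C@H]1CC[C@H]([C@H](OCOCCOC)CC/C(=C/CC/C=C(/CC[C@@H](OCOCCOC)[C@H]2CC[C@H](C(=C)C)[C@@H]2O[Si](C)(C)C(C)(C)C)CO)CO)[C@H]1O[Si](C)(C)C(C)(C)C
F6 | step 15 | tetraol bis(tert-butyldimethylsilyl) ether from F5 (MEM groups removed) | C=C(C)[C@H]1CC[C@H]([C@H](O)CC/C(=C/CC/C=C(/CC[C@@H](O)[C@H]2CC[C@H](C(=C)C)[C@@H]2O[Si](C)(C)C(C)(C)C)CO)CO)[C@H]1O[Si](C)(C)C(C)(C)C
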